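**Strategy.** Everything rests on the C14–C15 bond, the sp2–sp3 link between the bicyclic half and the C15–C30 dienyl chain. The key step exploits C14 of the side-chain olefin C13=C14 on ring B. C14 is the one carbon bearing three different carbon groups (C13, C15, methyl), so it enters as a CCl2 linchpin. In one pot, gem-dichloroalkene 16, homoallylic zinc reagent 25 and Me2Zn are joined by two successive Negishi couplings. These forge C14–C15, then C14–CH3, and fix the E geometry through the unequal reactivity of the two C–Cl bonds. Precursor 16, a cis-fused keto alcohol, comes from 6-methoxy-2-tetralone by Birch reduction and cis-selective conjugate methylation.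

Key step: step 17

Numbering: polypodane numbering is used.
- Ring A is C1–C5 and C10; ring B is C5–C10.
- Methyl groups are C23/C24 (on C4), C25 (on C10), C26 (on C8), C27 (on C14), C28 (on C18) and C29 (on C22).
- The side chain is C9–C11–C12–C13=C14–C15–C16–C17=C18–C19–C20–C21=C22–C30H2O.
- β is the face of the C10 methyl.

Remark on the chemistry: the SMILES encodes 5S,8R,9R,10S, that is H-5 on the same face as the C10 methyl (a cis-fused decalin). The route is designed for exactly this configuration, which is why trans-fused labdane chiral-pool materials are not used.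

## Bicyclic half

Step 1
Reactants: 1 6-methoxy-2-tetralone
Product: 2 6-methoxy-1,1-dimethyl-3,4-dihydronaphthalen-2(1H)-one
Conditions: KOt-Bu (2.2 equiv), MeI (2.5 equiv), t-BuOH–THF, 0 to 23 °C
Reagents that add atoms: iodomethane CI
Why: Double enolate C-alkylation: the benzylic α-carbon (future C4) is by far the most acidic position, so both methyl groups should enter there.

Step 2
Reactants: 2 6-methoxy-1,1-dimethyl-3,4-dihydronaphthalen-2(1H)-one
Product: 3 (R)-6-methoxy-1,1-dimethyl-1,2,3,4-tetrahydronaphthalen-2-ol
Conditions: (S)-Me-CBS (10 mol%), BH3·SMe2, THF, −20 °C; MeOH quench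
Reagents that add atoms: none
Why: Corey–Bakshi–Shibata reduction: the quaternary benzylic carbon and the CH2 group flanking the carbonyl differ strongly in size, so the (S)-catalyst should set C3 as R, the stereocentre from which all others are relayed.

Step 3
Reactants: 3 (R)-6-methoxy-1,1-dimethyl-1,2,3,4-tetrahydronaphthalen-2-ol
Product: 5 hydroxy enone (4aS,6R)-6-hydroxy-5,5-dimethyl-4,4a,5,6,7,8-hexahydronaphthalen-2(3H)-one, via dihydroanisole 4 (not isolated)
Conditions: Li, NH3 (l), t-BuOH, THF, −78 °C; then 2 M HCl, THF–MeOH, 23 °C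
Reagents that add atoms: water O
Why: Birch reduction followed by enol ether hydrolysis and acid equilibration of the β,γ- to the α,β-enone should set C5 under thermodynamic control, because C6 is forced equatorial on ring A and the epimer with H-5 cis to H-3 keeps the C3 hydroxyl equatorial; the minor epimer can be separated and re-equilibrated.

Step 4
Reactants: 5 hydroxy enone
Product: 6 cis-fused bis(trimethylsilyl) compound (8-trimethylsilyloxy-8(9)-ene; 3α-OTMS; 5β-H; 10β-methyl)
Conditions: MeMgBr (3 equiv), CuBr·SMe2 (20 mol%), TMSCl, DMPU, THF, −78 to −40 °C; Et3N quench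
Reagents that add atoms: methylmagnesium bromide C[Mg]Br; chlorotrimethylsilane C[Si](C)(C)Cl
Why: Copper-catalysed, TMSCl-accelerated conjugate addition: methyl should reach C10 anti to the bulky C4–C5 bond, that is on the face of H-5 (the known cis outcome for 4,4a,5,6,7,8-hexahydronaphthalen-2(3H)-ones), while TMSCl traps the enolate regiospecifically and masks the C3 oxygen.

Step 5
Reactants: 6 bis(trimethylsilyl) compound
Product: 8 9β-allyl 8-ketone (3α-OTMS), via lithium enolate 7 (not isolated)
Conditions: MeLi (1.05 equiv), THF, 0 °C; then allyl iodide, DMPU, −78 to −30 °C; AcOH quench at −78 °C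
Reagents that add atoms: allyl iodide C=CCI
Why: Silyl enol ether cleavage gives the regiodefined enolate, and kinetic allylation should occur on the convex β face, anti to the pseudoaxial C1–C10 bond and away from C4 folded under ring B, which sets C9; the cold acidic quench guards this epimerisable centre.

Step 6
Reactants: 8 9β-allyl 8-ketone
Product: 10 9β-allyl-8(26)-methylene-3α-ol, via silyl ether 9 (not isolated)
Conditions: Zn, CH2Br2, TiCl4, THF–CH2Cl2, 0 to 23 °C; work-up with 1 M HCl
Reagents that add atoms: dibromomethane BrCBr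
Why: Takai–Lombardo methylenation is non-basic, so the hindered ketone should be methylenated without enolisation and C9 is locked, and the dilute acid work-up removes the trimethylsilyl group.

Step 7
Reactants: 10 9β-allyl-8(26)-methylene-3α-ol
Product: 12 3α,13-diol with 8(26)-methylene, via bis-boron adduct 11 (not isolated)
Conditions: 9-BBN (2.2 equiv), THF, 0 to 23 °C; then NaOH, H2O2, 0 °C
Reagents that add atoms: hydrogen peroxide OO
Why: Anti-Markovnikov hydroboration–oxidation: bulky 9-BBN should select the open monosubstituted allyl terminus over the exocyclic methylene, which is flanked by the C9 chain and the C10 quaternary centre, as is usual for labdane-type 8-methylene groups.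

Step 8
Reactants: 12 3α,13-diol
Product: 13 3-keto 13-aldehyde with 8(26)-methylene
Conditions: Dess–Martin periodinane (2.5 equiv), NaHCO3, CH2Cl2, 0 to 23 °C
Reagents that add atoms: none
Why: Dess–Martin oxidation takes both alcohols to their final oxidation levels in one operation, erases the relay stereocentre C3, and leaves no epimerisable stereocentre.

Step 9
Reactants: 13 3-keto 13-aldehyde
Product: 14 14,14-dichloro-13-ene with 3-ketone and 8(26)-methylene
Conditions: PPh3, CCl4, MeCN, 0 to 23 °C
Reagents that add atoms: tetrachloromethane ClC(Cl)(Cl)Cl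
Why: Wittig-type gem-dichloroolefination with Ph3P=CCl2 formed in situ should take the aldehyde only, since the C3 ketone is flanked by the quaternary C4.

Step 10
Reactants: 14 dichloroalkene with 8(26)-methylene
Product: 16 (5S,8R,9R,10S)-8α-hydroxy-3-keto gem-dichloroalkene, via hydroperoxide 15 (not isolated)
Conditions: Co(acac)2 (20 mol%), PhSiH3, O2 (1 atm), THF, 0 to 23 °C; then P(OEt)3
Reagents that add atoms: dioxygen O=O
Why: Mukaiyama hydration: hydrogen-atom transfer should select the electron-rich 1,1-disubstituted olefin over the dichlorovinyl group, and O2 should capture the planar C8 radical on the α face, anti to the adjacent C9 chain and away from the C10 methyl, which sets C8.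

## Chain half

Step 11
Reactants: 17 geranyl acetate
Product: 18 (2E,6E)-8-hydroxy-3,7-dimethylocta-2,6-dienyl acetate
Conditions: SeO2 (10 mol%), t-BuOOH, salicylic acid (cat.), CH2Cl2, 23 °C
Reagents that add atoms: tert-butyl hydroperoxide CC(C)(C)OO
Why: Catalytic SeO2 allylic oxidation (ene reaction, then 2,3-sigmatropic shift) should attack the E-methyl of the terminal olefin, because the 2,3-olefin is deactivated by the allylic acetate.

Step 12
Reactants: 18 hydroxy acetate
Product: 19 (2E,6E)-8-(tert-butyldimethylsilyloxy)-3,7-dimethylocta-2,6-dienyl acetate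
Conditions: TBSCl, imidazole, CH2Cl2, 23 °C
Reagents that add atoms: tert-butyldimethylsilyl chloride CC(C)(C)[Si](C)(C)Cl
Why: Standard silylation masks the future C30 oxygen with a group that is inert to zerovalent palladium, unlike an allylic acetate.

Step 13
Reactants: 19 silyl ether acetate
Product: 20 (2E,6E)-8-(tert-butyldimethylsilyloxy)-3,7-dimethylocta-2,6-dien-1-ol
Conditions: K2CO3 (cat.), MeOH, 23 °C
Reagents that add atoms: none
Why: Base-catalysed transesterification removes the acetate and leaves the silyl ether untouched.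

Step 14
Reactants: 20 allylic alcohol
Product: 21 (2E,6E)-8-(tert-butyldimethylsilyloxy)-3,7-dimethylocta-2,6-dienal
Conditions: MnO2, CH2Cl2, 23 °C
Reagents that add atoms: none
Why: MnO2 oxidation of an allylic alcohol should give the enal with the E geometry kept.

Step 15
Reactants: 21 enal
Product: 22 tert-butyldimethylsilyl ether of (2E,6E)-2,6-dimethylnona-2,6,8-trien-1-ol
Conditions: Ph3PCH3Br, KOt-Bu, THF, 0 °C
Reagents that add atoms: methyltriphenylphosphonium bromide C[P+](c1ccccc1)(c1ccccc1)c1ccccc1.[Br-]
Why: Wittig methylenation adds C15 and gives the terminal 1,3-diene without touching the trisubstituted olefins.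

Step 16
Reactants: 22 triene
Product: 24 (2E,6E)-9-iodo-2,6-dimethylnona-2,6-dienyl tert-butyldimethylsilyl ether, via B-alkyl-9-BBN 23 (not isolated)
Conditions: 9-BBN, THF, 0 to 23 °C; then NaOMe, I2, MeOH–THF, 0 °C
Reagents that add atoms: iodine II
Why: 9-BBN should hydroborate only the terminal vinyl group of the diene to give the homoallylic borane, and base-induced iodinolysis transfers the primary alkyl group selectively to give the iodide.

## Union and end game

Step 17
Reactants: 16 8α-hydroxy-3-keto gem-dichloroalkene; 24 homoallylic iodide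
Product: 27 C30 tert-butyldimethylsilyl ether of alcohol 28 (13E,17E,21E), via alkylzinc iodide 25 (not isolated), via chloroalkene 26 (not isolated)
Conditions: 24, Zn dust, LiCl, THF, 35 °C; transfer (1.5 equiv) to 16, PdCl2(DPEphos) (3 mol%), THF, 23 °C; then Me2Zn (3 equiv), Pd(Pt-Bu3)2 (5 mol%), 60 °C
Reagents that add atoms: dimethylzinc C[Zn]C
Why: This is a double Negishi coupling on a 1,1-dichloroalkene linchpin, the closest known type being trans-selective monoalkylation of 1,1-dihalo-1-alkenes followed by substitution of the remaining halide. Zerovalent palladium should insert first into the C14–Cl bond trans to the C12 chain, the less hindered of the two; transmetalation with homoallylic zinc reagent 25 and reductive elimination from divalent palladium then forge C14–C15, the wide bite angle of DPEphos favouring reductive elimination over β-hydride elimination. The surviving C14–Cl bond of 26, cis to C12 and inert to the first catalyst at 23 °C, is then opened by the electron-rich Pd(Pt-Bu3)2 and methylated by Me2Zn with retention, so C15 ends trans and C27 cis to C12, which is the E olefin. No ring is closed and no stereocentre is made; the only stereochemical element set is the C13=C14 geometry, controlled by the order of the two substitutions. The step needs site selectivity between the two chlorides, secured by the C12 chain on C13, and chemoselectivity for C–Cl over the C3 ketone, the free C8 hydroxyl and the silyl ether, which the low basicity and low carbonyl reactivity of organozinc reagents should secure, with the excess of 25 covering slow protonolysis by the tertiary alcohol.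

Step 18
Reactants: 27 coupled silyl ether
Product: 28 primary allylic alcohol (deacetyl target; 30-hydroxy; 8α-hydroxy; 3-ketone)
Conditions: TBAF, THF, 0 to 23 °C
Reagents that add atoms: none
Why: Fluoride-mediated desilylation frees the primary allylic alcohol and touches neither the ketone nor the tertiary alcohol.

Step 19
Reactants: 28 primary allylic alcohol
Product: 29 target
Conditions: Ac2O, pyridine, DMAP (cat.), CH2Cl2, 0 °C
Reagents that add atoms: acetic anhydride CC(=O)OC(C)=O
Why: Acylation should take the unhindered primary alcohol only, since the tertiary C8 hydroxyl is inert under these mild conditions.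

## Compound list

1 | 6-methoxy-2-tetralone | COc1ccc2c(c1)CCC(=O)C2 | starting material
2 | 6-methoxy-1,1-dimethyl-3,4-dihydronaphthalen-2(1H)-one | COc1ccc2c(c1)CCC(=O)C2(C)C | intermediate
3 | (R)-6-methoxy-1,1-dimethyl-1,2,3,4-tetrahydronaphthalen-2-ol | COc1ccc2c(c1)CC[C@@H](O)C2(C)C | intermediate
4 | (R)-6-methoxy-1,1-dimethyl-1,2,3,4,5,8-hexahydronaphthalen-2-ol (dihydroanisole, not isolated) | COC1=CCC2=C(C1)CC[C@@H](O)C2(C)C | intermediate
5 | (4aS,6R)-6-hydroxy-5,5-dimethyl-4,4a,5,6,7,8-hexahydronaphthalen-2(3H)-one (3α-OH, 5β-H) | O=C1C=C2CC[C@@H](O)C(C)(C)[C@H]2CC1 | intermediate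
6 | cis-fused 8-trimethylsilyloxy-8(9)-ene, 3α-OTMS, 5β-H, 10β-methyl | C[Si](C)(C)OC1=C[C@@]2(C)CC[C@@H](O[Si](C)(C)C)C(C)(C)[C@H]2CC1 | intermediate
7 | lithium 8(9)-enolate, 3α-OTMS (not isolated) | [Li]OC1=C[C@@]2(C)CC[C@@H](O[Si](C)(C)C)C(C)(C)[C@H]2CC1 | intermediate
8 | 9β-allyl 8-ketone, 3α-OTMS | C=CC[C@@H]1[C@@]2(C)CC[C@@H](O[Si](C)(C)C)C(C)(C)[C@H]2CCC1=O | intermediate
9 | 9β-allyl-8(26)-methylene 3α-trimethylsilyl ether (not isolated) | C=CC[C@@H]1[C@@]2(C)CC[C@@H](O[Si](C)(C)C)C(C)(C)[C@H]2CCC1=C | intermediate
10 | 9β-allyl-8(26)-methylene-3α-ol | C=CC[C@@H]1[C@@]2(C)CC[C@@H](O)C(C)(C)[C@H]2CCC1=C | intermediate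
11 | C13 B-alkyl-9-BBN, C3 O-(9-BBN) borinate (not isolated) | C1CC2CCCC(C1)B2CCC[C@@H]1[C@@]2(C)CC[C@@H](OB3C4CCCC3CCC4)C(C)(C)[C@H]2CCC1=C | intermediate
12 | 3α,13-diol with 8(26)-methylene | OCCC[C@@H]1[C@@]2(C)CC[C@@H](O)C(C)(C)[C@H]2CCC1=C | intermediate
13 | 3-keto 13-aldehyde with 8(26)-methylene | O=CCC[C@@H]1[C@@]2(C)CCC(=O)C(C)(C)[C@H]2CCC1=C | intermediate
14 | 14,14-dichloro-13-ene, 3-ketone, 8(26)-methylene | ClC(Cl)=CCC[C@@H]1[C@@]2(C)CCC(=O)C(C)(C)[C@H]2CCC1=C | intermediate
15 | 8α-hydroperoxide (not isolated) | ClC(Cl)=CCC[C@@H]1[C@@]2(C)CCC(=O)C(C)(C)[C@H]2CC[C@@]1(C)OO | intermediate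
16 | (5S,8R,9R,10S)-8α-hydroxy-3-keto 14,14-dichloro-13-ene | ClC(Cl)=CCC[C@@H]1[C@@]2(C)CCC(=O)C(C)(C)[C@H]2CC[C@@]1(C)O | intermediate
17 | geranyl acetate | CC(C)=CCC/C(C)=C/COC(C)=O | starting material
18 | (2E,6E)-8-hydroxy-3,7-dimethylocta-2,6-dienyl acetate | OC/C(C)=C/CC/C(C)=C/COC(C)=O | intermediate
19 | (2E,6E)-8-(tert-butyldimethylsilyloxy)-3,7-dimethylocta-2,6-dienyl acetate | CC(C)(C)[Si](C)(C)OC/C(C)=C/CC/C(C)=C/COC(C)=O | intermediate
20 | (2E,6E)-8-(tert-butyldimethylsilyloxy)-3,7-dimethylocta-2,6-dien-1-ol | CC(C)(C)[Si](C)(C)OC/C(C)=C/CC/C(C)=C/CO | intermediate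
21 | (2E,6E)-8-(tert-butyldimethylsilyloxy)-3,7-dimethylocta-2,6-dienal | CC(C)(C)[Si](C)(C)OC/C(C)=C/CC/C(C)=C/C=O | intermediate
22 | tert-butyldimethylsilyl ether of (2E,6E)-2,6-dimethylnona-2,6,8-trien-1-ol | CC(C)(C)[Si](C)(C)OC/C(C)=C/CC/C(C)=C/C=C | intermediate
23 | homoallylic B-alkyl-9-BBN (not isolated) | CC(C)(C)[Si](C)(C)OC/C(C)=C/CC/C(C)=C/CCB1C2CCCC1CCC2 | intermediate
24 | (2E,6E)-9-iodo-2,6-dimethylnona-2,6-dienyl tert-butyldimethylsilyl ether | CC(C)(C)[Si](C)(C)OC/C(C)=C/CC/C(C)=C/CCI | intermediate
25 | homoallylic alkylzinc iodide (not isolated) | CC(C)(C)[Si](C)(C)OC/C(C)=C/CC/C(C)=C/CC[Zn]I | intermediate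
26 | (13Z)-14-chloroalkene, C15 trans to C12 (not isolated) | CC(C)(C)[Si](C)(C)OC/C(C)=C/CC/C(C)=C/CC/C(Cl)=C/CC[C@@H]1[C@@]2(C)CCC(=O)C(C)(C)[C@H]2CC[C@@]1(C)O | intermediate
27 | C30 tert-butyldimethylsilyl ether of 28 | CC(C)(C)[Si](C)(C)OC/C(C)=C/CC/C(C)=C/CC/C(C)=C/CC[C@@H]1[C@@]2(C)CCC(=O)C(C)(C)[C@H]2CC[C@@]1(C)O | intermediate
28 | (5S,8R,9R,10S,13E,17E,21E)-8,30-dihydroxypolypoda-13,17,21-trien-3-one | OC/C(C)=C/CC/C(C)=C/CC/C(C)=C/CC[C@@H]1[C@@]2(C)CCC(=O)C(C)(C)[C@H]2CC[C@@]1(C)O | intermediate
29 | target | CC(=O)OC/C(C)=C/CC/C(C)=C/CC/C(C)=C/CC[C@@H]1[C@@]2(C)CCC(=O)C(C)(C)[C@H]2CC[C@@]1(C)O | target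

Total step count: 19. Longest linear sequence: 13 steps (steps 1–10, then 17–19).

## Steps most likely to fail

**Step 4.** C10 lies next to the C5 centre that carries the quaternary C4, so the conjugate addition may stall or drift to 1,2-addition.
- Fallback: the angular methyl is made through a cyclopropane instead of a copper reagent. It sets out from 5 and comes back at 10.
- Silylation of 5 (TESCl, imidazole) gives the triethylsilyl ether enone F1.
- Luche reduction (NaBH4, CeCl3·7H2O) gives the pseudo-equatorial 8β-allylic alcohol F2, whose hydroxyl lies on the face of H-5.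
- Hydroxyl-directed Simmons–Smith cyclopropanation (Et2Zn, CH2I2) places CH2 across C9=C10 on the β face to give the cyclopropyl carbinol F3.
- Dess–Martin oxidation gives the cyclopropyl ketone F4.
- Li/NH3 cleaves the exocyclic C9–CH2 bond, the one that overlaps with the carbonyl. This reveals the 10β-methyl group and the same 8(9)-enolate, which is allylated with allyl iodide to the triethylsilyl analogue of 8, ketone F5.
- The conditions of step 6, whose acidic work-up also removes the triethylsilyl group, lead back to 10.

**Step 10.** Capture of the planar C8 radical by the very small O2 may show poor facial selectivity, and hydrogen-atom transfer to the dichlorovinyl group may compete.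
- Fallback: a concerted, sterically more demanding oxygen transfer replaces the radical hydration. It sets out from 14 and comes back at 16.
- Buffered m-CPBA should epoxidise the exocyclic olefin from the α face and ignore the electron-poor dichloroalkene, giving the 8α,26-epoxide F6.
- LiEt3BH opens the epoxide at the CH2 terminus and also reduces the C3 ketone, giving the 3,8-diol F7. It is drawn as the 3R alcohol; the configuration at C3 is of no consequence.
- Dess–Martin oxidation of the secondary alcohol returns to 16.

**Step 17.** Three things may go wrong: protonolysis of the zinc reagent by the C8 hydroxyl, double alkylation of the dichloride, or loss of olefin geometry during the second substitution in the same pot.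
- Fallback: boron replaces zinc, and the union is run as two separate operations. It sets out from 22 and 16 and comes back at 27.
- Borane 23, made from triene 22 as in step 16, is coupled directly with 16, so iodide 24 is skipped. This is a B-alkyl Suzuki–Miyaura monocoupling of the 1,1-dichloroalkene (Pd2(dba)3, Xantphos, K3PO4, KF, THF, 65 °C), which tolerates the free hydroxyl.
- Chloroalkene 26 is isolated and its geometry checked.
- A second Suzuki–Miyaura coupling (trimethylboroxine, Pd(OAc)2, SPhos, K3PO4, dioxane, 90 °C) methylates 26 and returns to 27.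
- New compounds: none F0.

## Further compounds

F1 | step 4 | (4aS,6R)-5,5-dimethyl-6-(triethylsilyloxy)-4,4a,5,6,7,8-hexahydronaphthalen-2(3H)-one | O=C1C=C2CC[C@@H](O[Si](CC)(CC)CC)C(C)(C)[C@H]2CC1
F2 | step 4 | 8β-allylic alcohol, 3α-OTES | O[C@@H]1C=C2CC[C@@H](O[Si](CC)(CC)CC)C(C)(C)[C@H]2CC1
F3 | step 4 | 9,10-β-methano cyclopropyl carbinol, 8β-OH, 3α-OTES | O[C@@H]1[C@@H]2C[C@@]23CC[C@@H](O[Si](CC)(CC)CC)C(C)(C)[C@H]3CC1
F4 | step 4 | 9,10-β-methano 8-ketone, 3α-OTES | O=C1[C@@H]2C[C@@]23CC[C@@H](O[Si](CC)(CC)CC)C(C)(C)[C@H]3CC1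
F5 | step 4 | 9β-allyl 8-ketone, 3α-OTES | C=CC[C@@H]1[C@@]2(C)CC[C@@H](O[Si](CC)(CC)CC)C(C)(C)[C@H]2CCC1=O
F6 | step 10 | 8α,26-epoxide of 14 | ClC(Cl)=CCC[C@@H]1[C@@]2(C)CCC(=O)C(C)(C)[C@H]2CC[C@@]13OC3
F7 | step 10 | 3,8α-diol gem-dichloroalkene | ClC(Cl)=CCC[C@@H]1[C@@]2(C)CC[C@@H](O)C(C)(C)[C@H]2CC[C@@]1(C)O
F0 | step 17 | none | none
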